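**Retrosynthetic overview**
- The target is three (2R,3R)-2,3-cis flavan units joined by two 3,4-trans C4–C6 bonds. Both are cut last (silver-promoted C4-cation/C6 Friedel–Crafts couplings), so one benzyl-protected monomer feeds units A, B and C.
- In that monomer, and hence in the middle unit B, the pyran ring is cut at O1–C8a and C4–C4a: a catechol-derived aryl iodide and an O1–C2–C3–C4 chain (a γ-bromo alcohol) are joined by a palladium/norbornene relay annulation.
- Enabling feature: O1 and C4 sit on the adjacent ring A carbons C8a and C4a; C8a is flanked by the C8 oxygen (the one ortho substituent the relay needs), C4a–H is the only ortho C–H, and C4 is still a primary CH2 carbon at this stage.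
- C2 and C3 come from an Evans glycolate syn-aldol; the C4 oxygen is added afterwards with DDQ, and the 4α-OH of unit C by ketone reduction.
- Order of ring and bond formation: pyran ring of the monomer (step 7), A–B bond (step 14), B–C bond (step 16), global deprotection (step 18).

Key step: step 7

Remark: flavan numbering (O1, C2, C3, C4, C4a, C5–C8, C8a) is used for every unit; A, B and C are the upper, middle and lower units, 4β means trans and 4α cis to the C3 oxygen.

**Step 1**
Reactants: 1 (S)-4-benzyl-1,3-oxazolidin-2-one; 2 2-(benzyloxy)acetyl chloride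
Product: 3 (S)-4-benzyl-3-[2-(benzyloxy)acetyl]-1,3-oxazolidin-2-one
Conditions: Et3N, DMAP (cat.), CH2Cl2, 0 °C → rt
Reagents that add atoms: none
Why: DMAP-catalysed N-acylation of the oxazolidinone by the acid chloride; no stereocentre is touched.

**Step 2**
Reactants: 3 (S)-4-benzyl-3-[2-(benzyloxy)acetyl]-1,3-oxazolidin-2-one; 4 4-(benzyloxy)benzaldehyde
Product: 7 (S)-4-benzyl-3-[(2S,3R)-2-(benzyloxy)-3-[4-(benzyloxy)phenyl]-3-hydroxypropanoyl]-1,3-oxazolidin-2-one, via dibutylboron Z-enolate 5 (not isolated), via dibutylboron aldolate 6 (not isolated)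
Conditions: Bu2BOTf, Et3N, CH2Cl2, −78 → 0 °C; then 4, −78 → 0 °C; MeOH, pH 7 buffer, H2O2
Reagents that add atoms: none
Why: Evans syn-aldol reaction: the boron Z-enolate adds through a Zimmerman–Traxler chair on the face opposite the auxiliary benzyl group, which should set the (2S,3R) syn stereodiad that becomes C3 and C2 of every flavan unit.

**Step 3**
Reactants: 7 the syn-aldol adduct
Product: 8 (1R,2R)-2-(benzyloxy)-1-[4-(benzyloxy)phenyl]propane-1,3-diol
Conditions: LiBH4, MeOH (1 equiv), THF, 0 °C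
Reagents that add atoms: none
Why: Reductive cleavage of the N-acyl oxazolidinone by hydride attack on the exocyclic carbonyl should release the diol and the auxiliary without touching the stereocentres.

**Step 4**
Reactants: 8 (1R,2R)-2-(benzyloxy)-1-[4-(benzyloxy)phenyl]propane-1,3-diol
Product: 9 (1R,2S)-2-(benzyloxy)-1-[4-(benzyloxy)phenyl]-3-bromopropan-1-ol
Conditions: CBr4 (1.1 equiv), PPh3, 2,6-lutidine, CH2Cl2, −20 → 0 °C
Reagents that add atoms: carbon tetrabromide BrC(Br)(Br)Br
Why: Appel bromination; the unhindered primary hydroxyl forms the alkoxyphosphonium ion much faster than the secondary benzylic one and is displaced by bromide at the CH2 group, leaving both stereocentres untouched (the descriptor at C2 changes only by priority).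

**Step 5**
Reactants: 10 3-bromobenzene-1,2-diol
Product: 11 1,2-bis(benzyloxy)-3-bromobenzene
Conditions: BnBr, K2CO3, DMF, 60 °C
Reagents that add atoms: benzyl bromide BrCc1ccccc1
Why: Williamson ether synthesis on both phenolic hydroxyls.

**Step 6**
Reactants: 11 1,2-bis(benzyloxy)-3-bromobenzene
Product: 12 1,2-bis(benzyloxy)-3-iodobenzene
Conditions: CuI (10 mol %), NaI, N,N′-dimethylethylenediamine, 1,4-dioxane, 110 °C
Reagents that add atoms: sodium iodide [Na+].[I-]
Why: Copper-catalysed aromatic Finkelstein halogen exchange gives the aryl iodide needed for fast oxidative addition in step 7.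

**Step 7**
Reactants: 12 1,2-bis(benzyloxy)-3-iodobenzene; 9 (1R,2S)-2-(benzyloxy)-1-[4-(benzyloxy)phenyl]-3-bromopropan-1-ol
Product: 13 (2R,3R)-3,7,8-tris(benzyloxy)-2-[4-(benzyloxy)phenyl]chromane (2,3-cis)
Conditions: Pd(OAc)2 (10 mol %), RuPhos (20 mol %), norbornene (1 equiv), Cs2CO3, 1,4-dioxane, 100 °C
Reagents that add atoms: none
Why: Proposed new method: oxidative addition of zerovalent palladium into the C8a–I bond of 12, norbornene insertion and C4a–H palladation should give the aryl–norbornyl palladacycle of divalent palladium, which takes up the primary C4–Br bond of 9 by SN2 oxidative addition (tetravalent palladium) and forms C4a–C4 by reductive elimination; with both ortho positions of C8a then filled, norbornene is extruded and the tethered C2 alkoxide (O1) closes the ring by C–O reductive elimination at C8a. The closest known reaction type is the palladium/norbornene (Catellani-type) annulation of aryl iodides with epoxides to 2,3-dihydrobenzofurans (ortho alkylation, ipso C–O closure), together with the ortho-alkylation/ipso-amination with bromoalkylamines; here the tether is one carbon longer. The pyran ring is closed as a formal [4+2] annulation, the final C–O reductive elimination passing through a seven-membered oxapalladacycle to give the six-membered ring. No stereocentre is formed: C2 and C3 are carried over from 9 with retention because neither the C2–O1 nor the C3–O bond is broken, which fixes the (2R,3R)-2,3-cis pattern. The regiochemistry (O1 on C8a, C4 on C4a) is fixed by the iodide position, with the C8 benzyloxy group as the single ortho substituent and C4a–H as the only ortho C–H, and closure to the six-membered ring by O1 is secured because O3 is benzylated. The bulky electron-rich RuPhos ligand is chosen to favour C–O reductive elimination over β-hydride elimination of the benzylic palladium alkoxide, and the carbonate base should be too weak to convert 9 into an oxetane at a competing rate.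

**Step 8**
Reactants: 13 (2R,3R)-3,7,8-tris(benzyloxy)-2-[4-(benzyloxy)phenyl]chromane
Product: 14 (2R,3R,4S)-3,7,8-tris(benzyloxy)-2-[4-(benzyloxy)phenyl]chroman-4-ol (2,3-cis-3,4-trans)
Conditions: DDQ (1.5 equiv), CH2Cl2/H2O (10:1), 0 °C → rt
Reagents that add atoms: water O
Why: DDQ abstracts the C4 hydride benzylic to ring A (cation stabilised by O1 and the para C7 benzyloxy group) and water adds anti to the axial C3 benzyloxy group, a known C4 oxygenation of protected flavan-3-ols that should give the 4β alcohol.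

**Step 9**
Reactants: 14 the 4β-alcohol
Product: 15 (2R,3S)-3,7,8-tris(benzyloxy)-2-[4-(benzyloxy)phenyl]chroman-4-one (2,3-cis)
Conditions: Dess–Martin periodinane, NaHCO3, CH2Cl2, 0 °C → rt
Reagents that add atoms: none
Why: Dess–Martin oxidation of the secondary benzylic alcohol under buffered conditions, which should not epimerise the α-benzyloxy centre C3.

**Step 10**
Reactants: 15 the 2,3-cis flavanone
Product: 16 (2R,3R,4R)-3,7,8-tris(benzyloxy)-2-[4-(benzyloxy)phenyl]chroman-4-ol (all-cis)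
Conditions: NaBH4, THF/MeOH, −20 → 0 °C
Reagents that add atoms: none
Why: Borohydride reduction of the 2,3-cis flavanone: hydride is delivered anti to the axial C3 benzyloxy group, so the new C4 hydroxyl should be cis to it (4α, 4R), as is known for 2,3-cis dihydroflavonols.

**Step 11**
Reactants: 16 the all-cis 4α-alcohol
Product: 17 (2R,3S,4R)-3,7,8-tris(benzyloxy)-2-[4-(benzyloxy)phenyl]chroman-4-yl acetate (all-cis)
Conditions: Ac2O, pyridine, DMAP (cat.), CH2Cl2, rt
Reagents that add atoms: acetic anhydride CC(=O)OC(C)=O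
Why: DMAP-catalysed acetylation masks the C4 hydroxyl so that it can neither act as an O-nucleophile nor ionise under the soft activation of steps 14 and 16.

**Step 12**
Reactants: 14 the 4β-alcohol
Product: 18 (2R,3R,4S)-6-bromo-3,7,8-tris(benzyloxy)-2-[4-(benzyloxy)phenyl]chroman-4-ol (2,3-cis-3,4-trans)
Conditions: NBS (1.05 equiv), CH2Cl2, −40 → 0 °C, dark
Reagents that add atoms: N-bromosuccinimide O=C1CCC(=O)N1Br
Why: Electrophilic aromatic bromination at C6 of ring A, the position para to O1 and ortho to the C7 benzyloxy group; the bromine blocks the only strongly nucleophilic ring position of the later electrophile.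

**Step 13**
Reactants: 18 the 6-bromo 4β-alcohol
Product: 19 (2R,3S,4S)-4-(benzylsulfanyl)-6-bromo-3,7,8-tris(benzyloxy)-2-[4-(benzyloxy)phenyl]chromane (2,3-cis-3,4-trans)
Conditions: BnSH (5 equiv), BF3·OEt2 (0.5 equiv), CH2Cl2, −20 °C
Reagents that add atoms: phenylmethanethiol SCc1ccccc1
Why: SN1 thioetherification: BF3 ionises the benzylic C4 hydroxyl and the thiol adds to the cation anti to the C3 benzyloxy and C2 aryl groups, which should give the 4β sulfide.

**Step 14**
Reactants: 19 the 6-bromo 4β-sulfide (unit A); 17 the all-cis 4α-acetate (unit B, 3 equiv)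
Product: 20 per-O-benzyl 6-bromoepioritin-(4β→6)-epioritin-4α-yl acetate (units A–B)
Conditions: AgBF4 (1.5 equiv), 2,6-di-tert-butyl-4-methylpyridine, THF, 0 °C
Reagents that add atoms: none
Why: Silver-promoted Friedel–Crafts flavanyl coupling: thiophilic activation of the sulfide gives the C4 cation of unit A, which C6 of 17 (para to O1, ortho to the C7 benzyloxy group) attacks anti to the C3 benzyloxy and C2 aryl groups, setting the 4β (3,4-trans) C4–C6 bond; the C6 bromine prevents self-condensation and the acetate of 17 should not be ionised by the soft Lewis acid.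

**Step 15**
Reactants: 20 the A–B dimer acetate
Product: 21 per-O-benzyl 6-bromoepioritin-(4β→6)-4β-(benzylsulfanyl)epioritin (units A–B)
Conditions: BnSH (5 equiv), BF3·OEt2 (1 equiv), CH2Cl2, −40 → −20 °C
Reagents that add atoms: phenylmethanethiol SCc1ccccc1
Why: SN1 exchange of the benzylic C4 acetate of unit B for the thiol under BF3 activation, anti to the C3 benzyloxy group (4β sulfide); the interflavanyl bond of this fully benzylated 5-deoxy system should survive at low temperature.

**Step 16**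
Reactants: 21 the A–B dimer sulfide; 17 the all-cis 4α-acetate (unit C, 3 equiv)
Product: 22 per-O-benzyl 6-bromoepioritin-(4β→6)-epioritin-(4β→6)-epioritin-4α-yl acetate (units A–B–C)
Conditions: AgBF4 (1.5 equiv), 2,6-di-tert-butyl-4-methylpyridine, THF, 0 °C
Reagents that add atoms: none
Why: Second silver-promoted Friedel–Crafts coupling of the same kind: the C4 cation of unit B is captured by C6 of 17 anti to its C3 benzyloxy group, which should set the second 4β (3,4-trans) C4–C6 bond and complete the trimer skeleton.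

**Step 17**
Reactants: 22 the trimer acetate
Product: 23 per-O-benzyl 6-bromoepioritin-(4β→6)-epioritin-(4β→6)-epioritin-4α-ol
Conditions: K2CO3 (cat.), MeOH/THF, rt
Reagents that add atoms: none
Why: Base-catalysed transesterification removes the lone acetate; no stereocentre is touched.

**Step 18**
Reactants: 23 the benzylated bromo trimer alcohol
Product: 24 epioritin-(4β→6)-epioritin-(4β→6)-epioritin-4α-ol (target)
Conditions: H2 (1 atm), Pd(OH)2/C, NaOAc, THF/MeOH/H2O, rt
Reagents that add atoms: none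
Why: Catalytic hydrogenolysis cleaves the twelve benzyl ethers and the aryl C–Br bond; the NaOAc buffer keeps the medium non-acidic so that the benzylic C4 hydroxyl of unit C and the interflavanyl bonds should survive.

**Compound list**
1 | (S)-4-benzyl-1,3-oxazolidin-2-one | O=C1N[C@@H](Cc2ccccc2)CO1 | starting material
2 | 2-(benzyloxy)acetyl chloride | O=C(Cl)COCc1ccccc1 | starting material
3 | (S)-4-benzyl-3-[2-(benzyloxy)acetyl]-1,3-oxazolidin-2-one | O=C(COCc1ccccc1)N1[C@@H](Cc2ccccc2)COC1=O | intermediate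
4 | 4-(benzyloxy)benzaldehyde | O=Cc1ccc(OCc2ccccc2)cc1 | starting material
5 | dibutylboron Z-enolate of 3 | CCCCB(CCCC)O/C(=C\OCc1ccccc1)N1[C@@H](Cc2ccccc2)COC1=O | intermediate (not isolated)
6 | dibutylboron aldolate of 7 | CCCCB(CCCC)O[C@H](c1ccc(OCc2ccccc2)cc1)[C@H](OCc1ccccc1)C(=O)N1[C@@H](Cc2ccccc2)COC1=O | intermediate (not isolated)
7 | (S)-4-benzyl-3-[(2S,3R)-2-(benzyloxy)-3-[4-(benzyloxy)phenyl]-3-hydroxypropanoyl]-1,3-oxazolidin-2-one | O[C@H](c1ccc(OCc2ccccc2)cc1)[C@H](OCc1ccccc1)C(=O)N1[C@@H](Cc2ccccc2)COC1=O | intermediate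
8 | (1R,2R)-2-(benzyloxy)-1-[4-(benzyloxy)phenyl]propane-1,3-diol | O[C@H](c1ccc(OCc2ccccc2)cc1)[C@H](OCc1ccccc1)CO | intermediate
9 | (1R,2S)-2-(benzyloxy)-1-[4-(benzyloxy)phenyl]-3-bromopropan-1-ol | O[C@H](c1ccc(OCc2ccccc2)cc1)[C@H](OCc1ccccc1)CBr | intermediate
10 | 3-bromobenzene-1,2-diol | Oc1cccc(Br)c1O | starting material
11 | 1,2-bis(benzyloxy)-3-bromobenzene | Brc1cccc(OCc2ccccc2)c1OCc1ccccc1 | intermediate
12 | 1,2-bis(benzyloxy)-3-iodobenzene | Ic1cccc(OCc2ccccc2)c1OCc1ccccc1 | intermediate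
13 | (2R,3R)-3,7,8-tris(benzyloxy)-2-[4-(benzyloxy)phenyl]chromane, 2,3-cis | c1cc2c(c(OCc3ccccc3)c1OCc1ccccc1)O[C@H](c1ccc(OCc3ccccc3)cc1)[C@H](OCc1ccccc1)C2 | intermediate
14 | (2R,3R,4S)-3,7,8-tris(benzyloxy)-2-[4-(benzyloxy)phenyl]chroman-4-ol, 2,3-cis-3,4-trans | c1cc2c(c(OCc3ccccc3)c1OCc1ccccc1)O[C@H](c1ccc(OCc3ccccc3)cc1)[C@H](OCc1ccccc1)[C@H]2O | intermediate
15 | (2R,3S)-3,7,8-tris(benzyloxy)-2-[4-(benzyloxy)phenyl]chroman-4-one, 2,3-cis | c1cc2c(c(OCc3ccccc3)c1OCc1ccccc1)O[C@H](c1ccc(OCc3ccccc3)cc1)[C@H](OCc1ccccc1)C2=O | intermediate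
16 | (2R,3R,4R)-3,7,8-tris(benzyloxy)-2-[4-(benzyloxy)phenyl]chroman-4-ol, all-cis | c1cc2c(c(OCc3ccccc3)c1OCc1ccccc1)O[C@H](c1ccc(OCc3ccccc3)cc1)[C@H](OCc1ccccc1)[C@@H]2O | intermediate
17 | (2R,3S,4R)-3,7,8-tris(benzyloxy)-2-[4-(benzyloxy)phenyl]chroman-4-yl acetate, all-cis | c1cc2c(c(OCc3ccccc3)c1OCc1ccccc1)O[C@H](c1ccc(OCc3ccccc3)cc1)[C@H](OCc1ccccc1)[C@@H]2OC(C)=O | intermediate
18 | (2R,3R,4S)-6-bromo-3,7,8-tris(benzyloxy)-2-[4-(benzyloxy)phenyl]chroman-4-ol, 2,3-cis-3,4-trans | Brc1cc2c(c(OCc3ccccc3)c1OCc1ccccc1)O[C@H](c1ccc(OCc3ccccc3)cc1)[C@H](OCc1ccccc1)[C@H]2O | intermediate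
19 | (2R,3S,4S)-4-(benzylsulfanyl)-6-bromo-3,7,8-tris(benzyloxy)-2-[4-(benzyloxy)phenyl]chromane, 2,3-cis-3,4-trans | Brc1cc2c(c(OCc3ccccc3)c1OCc1ccccc1)O[C@H](c1ccc(OCc3ccccc3)cc1)[C@H](OCc1ccccc1)[C@H]2SCc1ccccc1 | intermediate
20 | per-O-benzyl 6-bromoepioritin-(4β→6)-epioritin-4α-yl acetate: unit A (2R, 2,3-cis-3,4-trans, 6-bromo) bonded through C4 to C6 of unit B (2R, all-cis 4-acetate) | Brc1cc2c(c(OCc3ccccc3)c1OCc1ccccc1)O[C@H](c1ccc(OCc3ccccc3)cc1)[C@H](OCc1ccccc1)[C@H]2c1cc2c(c(OCc3ccccc3)c1OCc1ccccc1)O[C@H](c1ccc(OCc3ccccc3)cc1)[C@H](OCc1ccccc1)[C@@H]2OC(C)=O | intermediate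
21 | per-O-benzyl 6-bromoepioritin-(4β→6)-4β-(benzylsulfanyl)epioritin: as 20, with unit B carrying a 3,4-trans 4-benzylsulfanyl group in place of the acetate | Brc1cc2c(c(OCc3ccccc3)c1OCc1ccccc1)O[C@H](c1ccc(OCc3ccccc3)cc1)[C@H](OCc1ccccc1)[C@H]2c1cc2c(c(OCc3ccccc3)c1OCc1ccccc1)O[C@H](c1ccc(OCc3ccccc3)cc1)[C@H](OCc1ccccc1)[C@H]2SCc1ccccc1 | intermediate
22 | per-O-benzyl 6-bromoepioritin-(4β→6)-epioritin-(4β→6)-epioritin-4α-yl acetate: all units 2R and 2,3-cis, both C4–C6 bonds 3,4-trans, unit C all-cis 4-acetate | Brc1cc2c(c(OCc3ccccc3)c1OCc1ccccc1)O[C@H](c1ccc(OCc3ccccc3)cc1)[C@H](OCc1ccccc1)[C@H]2c1cc2c(c(OCc3ccccc3)c1OCc1ccccc1)O[C@H](c1ccc(OCc3ccccc3)cc1)[C@H](OCc1ccccc1)[C@H]2c1cc2c(c(OCc3ccccc3)c1OCc1ccccc1)O[C@H](c1ccc(OCc3ccccc3)cc1)[C@H](OCc1ccccc1)[C@@H]2OC(C)=O | intermediate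
23 | per-O-benzyl 6-bromoepioritin-(4β→6)-epioritin-(4β→6)-epioritin-4α-ol: as 22, with a free all-cis C4 hydroxyl on unit C | Brc1cc2c(c(OCc3ccccc3)c1OCc1ccccc1)O[C@H](c1ccc(OCc3ccccc3)cc1)[C@H](OCc1ccccc1)[C@H]2c1cc2c(c(OCc3ccccc3)c1OCc1ccccc1)O[C@H](c1ccc(OCc3ccccc3)cc1)[C@H](OCc1ccccc1)[C@H]2c1cc2c(c(OCc3ccccc3)c1OCc1ccccc1)O[C@H](c1ccc(OCc3ccccc3)cc1)[C@H](OCc1ccccc1)[C@@H]2O | intermediate
24 | epioritin-(4β→6)-epioritin-(4β→6)-epioritin-4α-ol: units A and B (2R,3R,4S), unit C (2R,3R,4R) | Oc1ccc([C@H]2Oc3c(ccc(O)c3O)[C@H](c3cc4c(c(O)c3O)O[C@H](c3ccc(O)cc3)[C@H](O)[C@H]4c3cc4c(c(O)c3O)O[C@H](c3ccc(O)cc3)[C@H](O)[C@@H]4O)[C@H]2O)cc1 | target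

**Totals**
Total step count: 18. Longest linear sequence: 14 steps (steps 1–4, 7–11, 14–18).

**Steps most likely to fail**

1. Step 7 (proposed new method). After ortho alkylation, the benzylic palladium alkoxide may undergo β-hydride elimination or the aryl–palladium species may be protonated before C–O reductive elimination, so ring closure fails; base-induced cyclisation of 9 to an oxetane may also drain the electrophile. The fallback sets out from 8 and 12 and comes back at 13. The primary hydroxyl of 8 is silylated (TBSCl, imidazole, DMF) to the silyl ether F1. Copper-catalysed Ullmann-type O-arylation of its secondary hydroxyl with 12 (CuI, 3,4,7,8-tetramethyl-1,10-phenanthroline, Cs2CO3, toluene, 110 °C; retention, since the carbinol C–O bond is not broken) should give the aryl ether F2. Fluoride (TBAF, THF) frees the primary alcohol F3 and Dess–Martin oxidation gives the aldehyde F4. BF3·OEt2 at −78 °C followed by Et3SiH should close the C4–C4a bond by intramolecular Friedel–Crafts hydroxyalkylation para to the C7 benzyloxy group and reduce the resulting benzylic alcohol, giving 13.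

2. Step 16. The hindered dimeric C4 cation may react sluggishly, so that elimination to the flav-3-ene or poor site selectivity between C6 and C5 of 17 takes over. The fallback sets out from 14 and comes back at 22 by reversing the order of assembly. Thioetherification of 14 (BnSH, BF3·OEt2, CH2Cl2, −20 °C) gives the unbrominated 4β-sulfide F5. Silver-promoted coupling of F5 with excess 17 (AgBF4, 2,6-di-tert-butyl-4-methylpyridine, THF, 0 °C) gives the B–C dimer acetate F6, whose upper unit keeps a free C6. Coupling of the bromine-capped monomeric sulfide 19 with F6 under the same conditions then forms the A–B bond through the less hindered monomeric cation and gives 22.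

3. Step 18. Over-reduction may remove the benzylic C4 hydroxyl of unit C by hydrogenolysis before all twelve benzyl ethers and the bromide are cleaved. The fallback sets out from 23 and comes back at 24. Dess–Martin oxidation of the only free hydroxyl gives the trimer ketone F7. Hydrogenolysis (H2, Pd(OH)2/C, NaOAc, THF/MeOH/H2O) then gives the free phenolic trimer ketone F8, whose vinylogous ester carbonyl should resist reduction. NaBH4 in MeOH at 0 °C, with hydride delivered anti to the axial C3 hydroxyl as in step 10, should give the 4α-alcohol 24.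

**Further compounds**
F1 | step 7 | (1R,2R)-2-(benzyloxy)-1-[4-(benzyloxy)phenyl]-3-[(tert-butyldimethylsilyl)oxy]propan-1-ol | O[C@H](c1ccc(OCc2ccccc2)cc1)[C@H](OCc1ccccc1)CO[Si](C)(C)C(C)(C)C
F2 | step 7 | 1,2-bis(benzyloxy)-3-{(1R,2R)-2-(benzyloxy)-1-[4-(benzyloxy)phenyl]-3-[(tert-butyldimethylsilyl)oxy]propoxy}benzene | c1ccc(OCc2ccccc2)c(OCc2ccccc2)c1O[C@H](c1ccc(OCc2ccccc2)cc1)[C@H](OCc1ccccc1)CO[Si](C)(C)C(C)(C)C
F3 | step 7 | (2R,3R)-2-(benzyloxy)-3-[4-(benzyloxy)phenyl]-3-[2,3-bis(benzyloxy)phenoxy]propan-1-ol | c1ccc(OCc2ccccc2)c(OCc2ccccc2)c1O[C@H](c1ccc(OCc2ccccc2)cc1)[C@H](OCc1ccccc1)CO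
F4 | step 7 | (2S,3R)-2-(benzyloxy)-3-[4-(benzyloxy)phenyl]-3-[2,3-bis(benzyloxy)phenoxy]propanal | c1ccc(OCc2ccccc2)c(OCc2ccccc2)c1O[C@H](c1ccc(OCc2ccccc2)cc1)[C@H](OCc1ccccc1)C=O
F5 | step 16 | (2R,3S,4S)-4-(benzylsulfanyl)-3,7,8-tris(benzyloxy)-2-[4-(benzyloxy)phenyl]chromane, 2,3-cis-3,4-trans | c1cc2c(c(OCc3ccccc3)c1OCc1ccccc1)O[C@H](c1ccc(OCc3ccccc3)cc1)[C@H](OCc1ccccc1)[C@H]2SCc1ccccc1
F6 | step 16 | per-O-benzyl epioritin-(4β→6)-epioritin-4α-yl acetate (units B–C, no bromine) | c1cc2c(c(OCc3ccccc3)c1OCc1ccccc1)O[C@H](c1ccc(OCc3ccccc3)cc1)[C@H](OCc1ccccc1)[C@H]2c1cc2c(c(OCc3ccccc3)c1OCc1ccccc1)O[C@H](c1ccc(OCc3ccccc3)cc1)[C@H](OCc1ccccc1)[C@@H]2OC(C)=O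
F7 | step 18 | per-O-benzyl 6-bromoepioritin-(4β→6)-epioritin-(4β→6)-(2R,3S)-2,3-cis-flavan-4-one (unit C as the 4-ketone) | Brc1cc2c(c(OCc3ccccc3)c1OCc1ccccc1)O[C@H](c1ccc(OCc3ccccc3)cc1)[C@H](OCc1ccccc1)[C@H]2c1cc2c(c(OCc3ccccc3)c1OCc1ccccc1)O[C@H](c1ccc(OCc3ccccc3)cc1)[C@H](OCc1ccccc1)[C@H]2c1cc2c(c(OCc3ccccc3)c1OCc1ccccc1)O[C@H](c1ccc(OCc3ccccc3)cc1)[C@H](OCc1ccccc1)C2=O
F8 | step 18 | epioritin-(4β→6)-epioritin-(4β→6)-(2R,3S)-3,7,8-trihydroxy-2-(4-hydroxyphenyl)chroman-4-one (free phenolic trimer ketone) | c1cc2c(c(O)c1O)O[C@H](c1ccc(O)cc1)[C@H](O)[C@H]2c1cc2c(c(O)c1O)O[C@H](c1ccc(O)cc1)[C@H](O)[C@H]2c1cc2c(c(O)c1O)O[C@H](c1ccc(O)cc1)[C@H](O)C2=O
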